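## The problem

The target 29 is a 5,7-dihydroxy-6-methoxyflavone whose ring A carries no hydrogen: C5 and C7 are phenols, C6 is a methyl ether, C8 bears an N-methylpyrrolidin-2-yl group, C8a the ring oxygen and C4a the carbonyl carbon of ring C. Two phenols flank a methyl ether that must survive, so the oxygens on C5, C6 and C7 need ethers of different lability. The oxygen on C8a must also be told apart from the one on C5, because either could close ring C onto C2 and only the C8a oxygen gives the right flavone. The single stereocentre is pyrrolidine C2 (R); no other stereocentre can relay to it, so it must come from a catalyst, an auxiliary or the chiral pool. That centre is a benzylic amine carbon between two oxygen-bearing ring carbons. Once a neighbouring phenol is free, loss of nitrogen toward an ortho-quinone methide (a retro-Mannich-type ionisation) can open the ring and erase the configuration, so the phenols are best unmasked late and cold. The tertiary amine is open to oxidation and the pyranone to ring-opening by hydroxide, which limits what can follow their installation. The enabling feature is that pyrrolidine C3, C4 and C5 are plain methylene groups and C2 carries only hydrogen and the aryl ring. The ring is therefore a formal (3+2) adduct of a three-carbon dipole and the C=N bond of an aldimine whose carbon sits on C8, the position where a symmetrical ring A phenol accepts a formyl group.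

## Retrosynthesis

**29 from 28.** The three O-benzyl bonds (C5, C7, C4') are cut last. Benzyl rather than methyl keeps the C6 methyl ether distinguishable. Keeping both ring A phenols masked until the final cold step protects the benzylic C–N bond from ionisation. The forward reaction must cleave benzyl ethers without touching the methyl ether or the stereocentre.

**28 from 25.** The O1–C2 bond of ring C is cut, leading to ynone 25. The ynone already has the oxidation level of the flavone, so no oxidant meets the tertiary amine, unlike a chalcone closure. Because C8a carries a MOM ether and C5 a benzyl ether, acid frees only the oxygen that must close. The forward reaction goes through amine adduct 26 and phenol 27, which cannot give the five-membered aurone.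

**25 from 19 and 23.** The C4a–C4 bond is cut. The only aryl hydrogen of 19 lies between the MOM ether and a benzyloxy group, so deprotonation there needs no regiochemical choice. A Friedel–Crafts acetylation of the free phenol would expose benzyl ethers to Lewis acid and free the ortho phenol several steps early. Weinreb amide 23 comes in one step from alkyne 20 and carbamoyl chloride 21, so the whole of rings B and C arrives as one fragment.

**19 from 13 through 18, 16 and 15.** These are functional group changes only. The N-methyl group of 19 is the reduced Boc carbonyl of 18, so no separate deprotection and methylation are needed. The C4 methylene of 18 comes from ketone 15 through tosylhydrazone 16, and 15 from the exocyclic methylidene of 13. These three steps are the price of the cycloaddition, which brings one carbon too many.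

**13 from 11 and 12 (key cut).** Pyrrolidine bonds C2–C3 and N–C5 are cut, giving N-Boc aldimine 11 and trimethylenemethane donor 12. Cutting the aryl–C2 bond instead would require a cross-coupling at an aryl carbon with two ortho substituents. Cutting N–C5 alone after adding a three-carbon organometallic to a chiral imine would need a stoichiometric auxiliary. The chosen cut forms the ring and the stereocentre together under catalyst control and reduces the problem to an aromatic aldehyde. The forward reaction must add to one face of a crowded, electron-rich imine.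

**11 from 8 and 9 through 10.** The C=N bond is cut. Amido sulfone 10, made from aldehyde 8 and carbamate 9, is a storable precursor from which the moisture-sensitive imine is released under anhydrous base just before use.

**8 from 6 through 7.** The MOM O–C bond and the ring–CHO bond are cut. Phenol 6 is symmetrical, its two ortho positions are identical and its para position is blocked, so formylation can give only 7. The second ortho position stays free and later becomes C4a.

**6 from 1 through 2, 3 and 4.** The phenol oxygen of 6 replaces the carboxyl carbon of 1 by way of aldehyde 4 and a Baeyer–Villiger oxidation. Ester 1 already has the 3,4,5-oxygen pattern with the central oxygen methylated, so the two flanking phenols can be benzylated without any selectivity problem.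

## Roads not taken

**Alternative 1:** Ring A itself is cut at the C4a–C8a bond. Cyclobutenone A2 would be made from a squaric ester by successive addition of a configurationally defined 2-lithio-N-Boc-pyrrolidine and an α-ethoxyvinyl lithium reagent, then O-methylation. Heating A2 opens it to a dienylketene whose 6π electrocyclisation gives phenol A1.
- Merits: the fully substituted ring A, with the pyrrolidine on C8 and the C8a phenol free, arises in about four operations. There is no Baeyer–Villiger, no formylation and no surplus carbon to remove. To this stage it is clearly shorter than the thirteen steps leading to 19.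
- Weak points: the stereocentre rests on a stoichiometric chiral diamine and an organolithium that keeps its configuration only when cold. Two additions to the four-membered ring must each go to the right carbonyl. Ring A emerges with ethyl (C5), methyl (C6) and isopropyl (C7) ethers, and ethyl can be told from methyl only by chelation to the C4 carbonyl at the very end. C4a must still be acylated next to a free phenol.
- Comparison: the chosen plan is longer but uses a catalytic source of chirality with both ligand enantiomers available. Its benzyl/MOM/methyl set is orthogonal by design, and its risk sits in one step rather than in several organolithium additions and a late ether differentiation.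

**Alternative 2:** Ring C is cut at C4a–C4, C4–C3 and O1–C2. Iodophenol A4, carbon monoxide and alkyne 20 would combine under PdCl2(PPh3)2 and diethylamine to give A3, which is the same compound as 28.
- Merits: this is the most convergent way to ring C, uses 20 directly and needs no organolithium. From 19 it would take three steps (unmasking, iodination, annulation), the same as steps 14 to 16, so in step count it is equal.
- Weak points: A4 has its phenol free next to the benzylic amine and must be iodinated in the presence of an oxidisable tertiary amine on a very electron-rich ring. Oxidative addition and CO insertion at a carbon with two ortho substituents are slow, so direct alkyne coupling without CO and five-membered closure compete. The free phenol is heated with base.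
- Comparison: this road also leaves the stereocentre unsolved. The chosen endgame sets against its convergence a metalation whose regiochemistry the substrate dictates, no gas, and a phenol that is never free before it closes.

**Alternative 3:** The C4–C3 bond is cut, with a temporary O–C2 bond. Nitrile oxide A6 would add to alkyne 20 to give 3,5-diarylisoxazole A5, whose N–O bond is later reduced to unveil the 1,3-dicarbonyl unit for acid closure.
- Merits: a nitrile oxide with two ortho substituents does not dimerise and can be handled. The cycloaddition is metal-free, regioselective and tolerant of crowding, probably more so than the acylation of a hindered aryllithium. The isoxazole is a robust carrier.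
- Weak points: the sequence is long (C4a formylation, oxime, oxidation, cycloaddition, N–O cleavage, closure). Formylation by lithiation at the N-Boc stage competes with deprotonation at the benzylic carbon next to the carbamate. After the flavone exists the Boc group can no longer be reduced to methyl and must be removed and replaced by reductive methylation.
- Comparison: the chosen route reaches 28 from 18 in four steps and stays redox-neutral after step 13, which outweighs the milder bond formation of this road.

Key step: step 9

Remark: compounds 1, 9, 12, 20 and 21 are taken as purchasable.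
Remark: the ligand enantiomer in step 9 is the one that sends the nucleophile to the Re face of the imine carbon; this assignment rests on analogy with simpler N-Boc aryl aldimines and would be checked on 13, both ligand enantiomers being accessible.

## Route

Step 1
Reactants: 1 methyl 3,5-dihydroxy-4-methoxybenzoate
Product: 2 methyl 3,5-bis(benzyloxy)-4-methoxybenzoate
Conditions: BnBr, K2CO3, DMF, 60 °C
Reagents that add atoms: benzyl bromide, BrCc1ccccc1
Why: Williamson etherification of both phenols; the methyl ester is inert to K2CO3 in DMF.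

Step 2
Reactants: 2 methyl 3,5-bis(benzyloxy)-4-methoxybenzoate
Product: 3 [3,5-bis(benzyloxy)-4-methoxyphenyl]methanol
Conditions: LiAlH4, THF, 0 °C to rt
Reagents that add atoms: none
Why: Hydride reduction of the ester to the benzylic alcohol; aryl ethers are untouched.

Step 3
Reactants: 3 [3,5-bis(benzyloxy)-4-methoxyphenyl]methanol
Product: 4 3,5-bis(benzyloxy)-4-methoxybenzaldehyde
Conditions: MnO2, CH2Cl2, rt
Reagents that add atoms: none
Why: MnO2 oxidises benzylic alcohols selectively to aldehydes without over-oxidation.

Step 4
Reactants: 4 3,5-bis(benzyloxy)-4-methoxybenzaldehyde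
Product: 6 3,5-bis(benzyloxy)-4-methoxyphenol, via aryl formate 5 (not isolated)
Conditions: mCPBA, CH2Cl2, 0 °C to rt; then K2CO3, MeOH, rt
Reagents that add atoms: 3-chloroperoxybenzoic acid, O=C(OO)c1cccc(Cl)c1
Why: Baeyer–Villiger (Dakin-type) oxidation in which the electron-rich trialkoxyaryl group migrates in preference to hydrogen to give formate 5, which mild methanolysis turns into the phenol; this is the standard change for 3,4,5-trialkoxybenzaldehydes.

Step 5
Reactants: 6 3,5-bis(benzyloxy)-4-methoxyphenol
Product: 7 2,4-bis(benzyloxy)-6-hydroxy-3-methoxybenzaldehyde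
Conditions: MgCl2, Et3N, (CH2O)n, MeCN, reflux
Reagents that add atoms: paraformaldehyde (as formaldehyde), C=O
Why: Magnesium-mediated ortho-formylation (Casnati–Skattebøl): the magnesium phenoxide delivers formaldehyde to the ortho carbon and a second formaldehyde accepts hydride. The two ortho positions of 6 are equivalent and the para position is blocked, so only one aldehyde can form.

Step 6
Reactants: 7 2,4-bis(benzyloxy)-6-hydroxy-3-methoxybenzaldehyde
Product: 8 2,4-bis(benzyloxy)-3-methoxy-6-(methoxymethoxy)benzaldehyde
Conditions: MOMCl, i-Pr2NEt, CH2Cl2, 0 °C to rt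
Reagents that add atoms: chloromethyl methyl ether, COCCl
Why: O-alkylation of the phenol under amine base; the MOM ether is the one ring A oxygen that mild acid will later free, and it serves as the metalation director in step 15.

Step 7
Reactants: 8 2,4-bis(benzyloxy)-3-methoxy-6-(methoxymethoxy)benzaldehyde; 9 tert-butyl carbamate
Product: 10 tert-butyl N-[(benzenesulfonyl){2,4-bis(benzyloxy)-3-methoxy-6-(methoxymethoxy)phenyl}methyl]carbamate (racemic)
Conditions: PhSO2Na, HCO2H, THF/H2O, rt
Reagents that add atoms: sodium benzenesulfinate (PhSO2Na), [Na+].[O-]S(=O)c1ccccc1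
Why: Three-component Mannich-type condensation to the α-amido sulfone, the usual bench-stable precursor of N-Boc aldimines; the centre formed is racemic and is destroyed in step 8.

Step 8
Reactants: 10 tert-butyl N-[(benzenesulfonyl){2,4-bis(benzyloxy)-3-methoxy-6-(methoxymethoxy)phenyl}methyl]carbamate
Product: 11 tert-butyl N-{(E)-[2,4-bis(benzyloxy)-3-methoxy-6-(methoxymethoxy)phenyl]methylidene}carbamate
Conditions: K2CO3, Na2SO4, THF, reflux; filtered, concentrated and used directly
Reagents that add atoms: none
Why: Base-induced elimination of benzenesulfinate under anhydrous conditions releases the N-Boc aldimine; it has no α-hydrogen, so it cannot tautomerise, and the E isomer is the stable one.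

Step 9
Reactants: 11 tert-butyl N-{(E)-[2,4-bis(benzyloxy)-3-methoxy-6-(methoxymethoxy)phenyl]methylidene}carbamate; 12 2-[(trimethylsilyl)methyl]prop-2-en-1-yl acetate
Product: 13 tert-butyl (2R)-2-[2,4-bis(benzyloxy)-3-methoxy-6-(methoxymethoxy)phenyl]-4-methylidenepyrrolidine-1-carboxylate
Conditions: Pd(dba)2 (5 mol %), BINOL-derived phosphoramidite with a trans-2,5-di(2-naphthyl)pyrrolidine amine part (10 mol %), toluene, 4 °C to rt
Reagents that add atoms: none
Why: Zerovalent palladium ionises the allylic acetate of 12 and the displaced acetate removes the silyl group, giving the zwitterionic palladium–trimethylenemethane complex. Its carbanionic terminus adds to the imine carbon of 11 (bond C2–C3), and the carbamate nitrogen anion so formed attacks a terminus of the cationic π-allylpalladium unit (bond N–C5), releasing the catalyst. The ring therefore closes stepwise by intramolecular allylic amination, a 5-exo-tet-type attack on the allyl terminus that leaves the third carbon as the exocyclic methylidene. The closest known reaction type is the palladium-catalysed enantioselective trimethylenemethane (3+2) cycloaddition to N-Boc aryl aldimines with BINOL–pyrrolidine phosphoramidites. The only new stereocentre, C2, is set in the carbon–carbon bond-forming addition, where the ligand on palladium selects the Re face of the imine carbon, which corresponds to 2R. The step needs enantiofacial selectivity and preference for C=N addition over protodesilylation of the donor; the single E geometry of 11, the absence of α-hydrogens and the Boc group, which keeps the crowded, electron-rich imine electrophilic and the nitrogen anion able to close, provide for both. Benzyl, MOM and methyl ethers are inert under these neutral conditions.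

Step 10
Reactants: 13 tert-butyl (2R)-2-[2,4-bis(benzyloxy)-3-methoxy-6-(methoxymethoxy)phenyl]-4-methylidenepyrrolidine-1-carboxylate
Product: 15 tert-butyl (2R)-2-[2,4-bis(benzyloxy)-3-methoxy-6-(methoxymethoxy)phenyl]-4-oxopyrrolidine-1-carboxylate, via diol 14 (not isolated)
Conditions: OsO4 (cat.), NaIO4, 2,6-lutidine, dioxane/H2O, rt
Reagents that add atoms: osmium tetroxide (oxygen carrier), O=[Os](=O)(=O)=O; sodium periodate (NaIO4, stoichiometric oxygen source), [Na+].[O-]I(=O)(=O)=O
Why: Lemieux–Johnson cleavage: osmylation of the 1,1-disubstituted alkene gives diol 14, which periodate cleaves to the ketone; the electron-rich arene is left alone, which ozone would not guarantee. C2 is not α to the new carbonyl, and without strong base the carbamate nitrogen does not eliminate.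

Step 11
Reactants: 15 tert-butyl (2R)-2-[2,4-bis(benzyloxy)-3-methoxy-6-(methoxymethoxy)phenyl]-4-oxopyrrolidine-1-carboxylate
Product: 16 tert-butyl (2R)-2-[2,4-bis(benzyloxy)-3-methoxy-6-(methoxymethoxy)phenyl]-4-[2-(4-methylbenzenesulfonyl)hydrazinylidene]pyrrolidine-1-carboxylate (C=N isomers)
Conditions: TsNHNH2, MeOH, rt
Reagents that add atoms: 4-methylbenzenesulfonohydrazide, Cc1ccc(cc1)S(=O)(=O)NN
Why: Condensation of the ketone with tosylhydrazide under neutral conditions; Boc, MOM and the stereocentre are not affected.

Step 12
Reactants: 16 tert-butyl (2R)-2-[2,4-bis(benzyloxy)-3-methoxy-6-(methoxymethoxy)phenyl]-4-[2-(4-methylbenzenesulfonyl)hydrazinylidene]pyrrolidine-1-carboxylate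
Product: 18 tert-butyl (2R)-2-[2,4-bis(benzyloxy)-3-methoxy-6-(methoxymethoxy)phenyl]pyrrolidine-1-carboxylate, via tosylhydrazine 17 (not isolated)
Conditions: catecholborane, CHCl3, 0 °C; then NaOAc·3H2O, reflux
Reagents that add atoms: none
Why: Caglioti-type tosylhydrazone deoxygenation in its mild catecholborane form: hydroboration of the C=N bond gives hydrazine 17 (as its N-boryl derivative), and acetate triggers loss of sulfinate and then of dinitrogen, leaving the methylene. Neither strong base nor strong acid is present, so the β-amino ketone stage is left without epimerisation risk and Boc and MOM survive.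

Step 13
Reactants: 18 tert-butyl (2R)-2-[2,4-bis(benzyloxy)-3-methoxy-6-(methoxymethoxy)phenyl]pyrrolidine-1-carboxylate
Product: 19 (2R)-2-[2,4-bis(benzyloxy)-3-methoxy-6-(methoxymethoxy)phenyl]-1-methylpyrrolidine
Conditions: LiAlH4, THF, reflux
Reagents that add atoms: none
Why: LiAlH4 reduces the tert-butyl carbamate to the N-methyl amine, so the Boc carbonyl carbon becomes the N-methyl group; the ethers are inert and the stereocentre is not involved.

Step 14
Reactants: 20 1-(benzyloxy)-4-ethynylbenzene; 21 N-methoxy-N-methylcarbamoyl chloride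
Product: 23 3-[4-(benzyloxy)phenyl]-N-methoxy-N-methylprop-2-ynamide, via lithium acetylide 22 (not isolated)
Conditions: n-BuLi, THF, −78 °C; then 21, −78 to 0 °C
Reagents that add atoms: none
Why: Deprotonation of the terminal alkyne and acylation of acetylide 22 with the carbamoyl chloride, the usual preparation of alkynyl Weinreb amides.

Step 15
Reactants: 19 (2R)-2-[2,4-bis(benzyloxy)-3-methoxy-6-(methoxymethoxy)phenyl]-1-methylpyrrolidine; 23 3-[4-(benzyloxy)phenyl]-N-methoxy-N-methylprop-2-ynamide
Product: 25 1-{2,4-bis(benzyloxy)-3-methoxy-6-(methoxymethoxy)-5-[(2R)-1-methylpyrrolidin-2-yl]phenyl}-3-[4-(benzyloxy)phenyl]prop-2-yn-1-one, via aryllithium 24 (not isolated)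
Conditions: n-BuLi, THF, 0 °C; then 23, −78 °C; cold aq. NH4Cl
Reagents that add atoms: none
Why: Directed ortho-metalation: the only aryl C–H of 19 lies between the MOM ether and a benzyloxy group, both of which hold the base, so 24 forms at the future C4a. Weinreb amide 23 stops at the chelated tetrahedral adduct and gives the ynone on quench (Weinreb ketone synthesis); the benzylic C–H next to the N-methyl nitrogen is not acidic.

Step 16
Reactants: 25 1-{2,4-bis(benzyloxy)-3-methoxy-6-(methoxymethoxy)-5-[(2R)-1-methylpyrrolidin-2-yl]phenyl}-3-[4-(benzyloxy)phenyl]prop-2-yn-1-one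
Product: 28 5,7-bis(benzyloxy)-2-[4-(benzyloxy)phenyl]-6-methoxy-8-[(2R)-1-methylpyrrolidin-2-yl]-4H-chromen-4-one, via diethylamino enone 26 (not isolated), via phenol enaminone 27 (not isolated)
Conditions: Et2NH, MeOH, rt; then conc. HCl, MeOH, 45 °C; NaHCO3 work-up
Reagents that add atoms: none
Why: Conjugate addition of the secondary amine gives enaminone 26; acid then cleaves the MOM acetal and phenol 27 closes on the β-carbon with loss of diethylamine (6-endo-trig addition–elimination, the enaminone route to chromones). Only the C8a oxygen is free because C5 stays benzylated, and an enaminone cannot give the five-membered aurone; the amine is protonated and the phenol is consumed as it forms.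

Step 17
Reactants: 28 5,7-bis(benzyloxy)-2-[4-(benzyloxy)phenyl]-6-methoxy-8-[(2R)-1-methylpyrrolidin-2-yl]-4H-chromen-4-one
Product: 29 5,7-dihydroxy-2-(4-hydroxyphenyl)-6-methoxy-8-[(2R)-1-methylpyrrolidin-2-yl]-4H-chromen-4-one
Conditions: BCl3, pentamethylbenzene, CH2Cl2, −78 °C; MeOH quench
Reagents that add atoms: none
Why: BCl3 cleaves aryl benzyl ethers at low temperature while pentamethylbenzene traps the benzyl cations, which prevents C-benzylation of the electron-rich rings. The methyl ether is much slower to cleave at −78 °C, and the cold, short exposure limits ionisation of the benzylic C–N bond.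

## Compound list

1 | methyl 3,5-dihydroxy-4-methoxybenzoate | COC(=O)c1cc(O)c(OC)c(O)c1 | starting material
2 | methyl 3,5-bis(benzyloxy)-4-methoxybenzoate | COC(=O)c1cc(OCc2ccccc2)c(OC)c(OCc2ccccc2)c1 | intermediate
3 | [3,5-bis(benzyloxy)-4-methoxyphenyl]methanol | OCc1cc(OCc2ccccc2)c(OC)c(OCc2ccccc2)c1 | intermediate
4 | 3,5-bis(benzyloxy)-4-methoxybenzaldehyde | O=Cc1cc(OCc2ccccc2)c(OC)c(OCc2ccccc2)c1 | intermediate
5 | 3,5-bis(benzyloxy)-4-methoxyphenyl formate | O=COc1cc(OCc2ccccc2)c(OC)c(OCc2ccccc2)c1 | intermediate
6 | 3,5-bis(benzyloxy)-4-methoxyphenol | Oc1cc(OCc2ccccc2)c(OC)c(OCc2ccccc2)c1 | intermediate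
7 | 2,4-bis(benzyloxy)-6-hydroxy-3-methoxybenzaldehyde | O=Cc1c(O)cc(OCc2ccccc2)c(OC)c1OCc1ccccc1 | intermediate
8 | 2,4-bis(benzyloxy)-3-methoxy-6-(methoxymethoxy)benzaldehyde | COCOc1cc(OCc2ccccc2)c(OC)c(OCc2ccccc2)c1C=O | intermediate
9 | tert-butyl carbamate | CC(C)(C)OC(N)=O | starting material
10 | tert-butyl N-[(benzenesulfonyl){2,4-bis(benzyloxy)-3-methoxy-6-(methoxymethoxy)phenyl}methyl]carbamate (racemic) | CC(C)(C)OC(=O)NC(c1c(OCOC)cc(OCc2ccccc2)c(OC)c1OCc1ccccc1)S(=O)(=O)c1ccccc1 | intermediate
11 | tert-butyl N-{(E)-[2,4-bis(benzyloxy)-3-methoxy-6-(methoxymethoxy)phenyl]methylidene}carbamate | CC(C)(C)OC(=O)/N=C/c1c(OCOC)cc(OCc2ccccc2)c(OC)c1OCc1ccccc1 | intermediate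
12 | 2-[(trimethylsilyl)methyl]prop-2-en-1-yl acetate | CC(=O)OCC(=C)C[Si](C)(C)C | starting material
13 | tert-butyl (2R)-2-[2,4-bis(benzyloxy)-3-methoxy-6-(methoxymethoxy)phenyl]-4-methylidenepyrrolidine-1-carboxylate | COCOc1cc(OCc2ccccc2)c(OC)c(OCc2ccccc2)c1[C@H]1CC(=C)CN1C(=O)OC(C)(C)C | intermediate
14 | tert-butyl (2R)-2-[2,4-bis(benzyloxy)-3-methoxy-6-(methoxymethoxy)phenyl]-4-hydroxy-4-(hydroxymethyl)pyrrolidine-1-carboxylate (both C4 epimers) | COCOc1cc(OCc2ccccc2)c(OC)c(OCc2ccccc2)c1[C@H]1CC(O)(CO)CN1C(=O)OC(C)(C)C | intermediate
15 | tert-butyl (2R)-2-[2,4-bis(benzyloxy)-3-methoxy-6-(methoxymethoxy)phenyl]-4-oxopyrrolidine-1-carboxylate | COCOc1cc(OCc2ccccc2)c(OC)c(OCc2ccccc2)c1[C@H]1CC(=O)CN1C(=O)OC(C)(C)C | intermediate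
16 | tert-butyl (2R)-2-[2,4-bis(benzyloxy)-3-methoxy-6-(methoxymethoxy)phenyl]-4-[2-(4-methylbenzenesulfonyl)hydrazinylidene]pyrrolidine-1-carboxylate (C=N isomers) | COCOc1cc(OCc2ccccc2)c(OC)c(OCc2ccccc2)c1[C@H]1CC(=NNS(=O)(=O)c2ccc(C)cc2)CN1C(=O)OC(C)(C)C | intermediate
17 | tert-butyl (2R)-2-[2,4-bis(benzyloxy)-3-methoxy-6-(methoxymethoxy)phenyl]-4-[2-(4-methylbenzenesulfonyl)hydrazin-1-yl]pyrrolidine-1-carboxylate (both C4 epimers) | COCOc1cc(OCc2ccccc2)c(OC)c(OCc2ccccc2)c1[C@H]1CC(NNS(=O)(=O)c2ccc(C)cc2)CN1C(=O)OC(C)(C)C | intermediate
18 | tert-butyl (2R)-2-[2,4-bis(benzyloxy)-3-methoxy-6-(methoxymethoxy)phenyl]pyrrolidine-1-carboxylate | COCOc1cc(OCc2ccccc2)c(OC)c(OCc2ccccc2)c1[C@H]1CCCN1C(=O)OC(C)(C)C | intermediate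
19 | (2R)-2-[2,4-bis(benzyloxy)-3-methoxy-6-(methoxymethoxy)phenyl]-1-methylpyrrolidine | COCOc1cc(OCc2ccccc2)c(OC)c(OCc2ccccc2)c1[C@H]1CCCN1C | intermediate
20 | 1-(benzyloxy)-4-ethynylbenzene | C#Cc1ccc(OCc2ccccc2)cc1 | starting material
21 | N-methoxy-N-methylcarbamoyl chloride | CON(C)C(Cl)=O | starting material
22 | {[4-(benzyloxy)phenyl]ethynyl}lithium | [Li]C#Cc1ccc(OCc2ccccc2)cc1 | intermediate
23 | 3-[4-(benzyloxy)phenyl]-N-methoxy-N-methylprop-2-ynamide | CON(C)C(=O)C#Cc1ccc(OCc2ccccc2)cc1 | intermediate
24 | {2,4-bis(benzyloxy)-3-methoxy-6-(methoxymethoxy)-5-[(2R)-1-methylpyrrolidin-2-yl]phenyl}lithium | COCOc1c([Li])c(OCc2ccccc2)c(OC)c(OCc2ccccc2)c1[C@H]1CCCN1C | intermediate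
25 | 1-{2,4-bis(benzyloxy)-3-methoxy-6-(methoxymethoxy)-5-[(2R)-1-methylpyrrolidin-2-yl]phenyl}-3-[4-(benzyloxy)phenyl]prop-2-yn-1-one | COCOc1c(C(=O)C#Cc2ccc(OCc3ccccc3)cc2)c(OCc2ccccc2)c(OC)c(OCc2ccccc2)c1[C@H]1CCCN1C | intermediate
26 | 1-{2,4-bis(benzyloxy)-3-methoxy-6-(methoxymethoxy)-5-[(2R)-1-methylpyrrolidin-2-yl]phenyl}-3-[4-(benzyloxy)phenyl]-3-(diethylamino)prop-2-en-1-one (alkene isomers) | COCOc1c(C(=O)C=C(N(CC)CC)c2ccc(OCc3ccccc3)cc2)c(OCc2ccccc2)c(OC)c(OCc2ccccc2)c1[C@H]1CCCN1C | intermediate
27 | 1-{2,4-bis(benzyloxy)-6-hydroxy-3-methoxy-5-[(2R)-1-methylpyrrolidin-2-yl]phenyl}-3-[4-(benzyloxy)phenyl]-3-(diethylamino)prop-2-en-1-one (alkene isomers) | Oc1c(C(=O)C=C(N(CC)CC)c2ccc(OCc3ccccc3)cc2)c(OCc2ccccc2)c(OC)c(OCc2ccccc2)c1[C@H]1CCCN1C | intermediate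
28 | 5,7-bis(benzyloxy)-2-[4-(benzyloxy)phenyl]-6-methoxy-8-[(2R)-1-methylpyrrolidin-2-yl]-4H-chromen-4-one | COc1c(OCc2ccccc2)c([C@H]2CCCN2C)c2oc(-c3ccc(OCc4ccccc4)cc3)cc(=O)c2c1OCc1ccccc1 | intermediate
29 | 5,7-dihydroxy-2-(4-hydroxyphenyl)-6-methoxy-8-[(2R)-1-methylpyrrolidin-2-yl]-4H-chromen-4-one | COc1c(O)c([C@H]2CCCN2C)c2oc(-c3ccc(O)cc3)cc(=O)c2c1O | target

## Step count and risk

Total step count: 17. Longest linear sequence: 16 steps (steps 1 to 13 and 15 to 17, from 1 to 29); step 14 is a one-step side branch.

**Step 9 (key step).** The two ortho alkoxy groups shield the imine carbon and lower its electrophilicity, so protodesilylation of the donor and hydrolysis of the imine by traces of water may outrun the cycloaddition. Because the aryl ring is twisted out of the C=N plane, facial discrimination by the ligand may also be weaker than with flat aryl aldimines. Fallback: setting out from 8, condensation with TsNH2 and Ti(OEt)4 would give N-[(E)-{2,4-bis(benzyloxy)-3-methoxy-6-(methoxymethoxy)phenyl}methylidene]-4-methylbenzenesulfonamide F1, a more electrophilic imine that is robust to hydrolysis. The same Pd(dba)2/phosphoramidite cycloaddition with 12 would give (2R)-2-[2,4-bis(benzyloxy)-3-methoxy-6-(methoxymethoxy)phenyl]-4-methylidene-1-(4-methylbenzenesulfonyl)pyrrolidine F2. Reductive detosylation with SmI2, Et3N and water would give (2R)-2-[2,4-bis(benzyloxy)-3-methoxy-6-(methoxymethoxy)phenyl]-4-methylidenepyrrolidine F3, and Boc2O would bring the route back at 13.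

**Step 7.** The condensation is an equilibrium that the hindered, electron-rich aldehyde may not favour, especially if the sulfone fails to crystallise out, and days in formic acid may cause slow loss of the MOM group. Fallback: setting out from 8, an aza-Wittig reaction with Ph3P=NBoc in refluxing toluene gives 11 directly under neutral conditions, bypassing 10; no new compound arises.

**Step 12.** Hydroboration of the hydrazone may be incomplete, or elimination toward an alkene may compete with reduction, and the Lewis-acidic borane may attack the MOM group. Fallback: setting out from 15, NaBH4 in MeOH would give tert-butyl (2R)-2-[2,4-bis(benzyloxy)-3-methoxy-6-(methoxymethoxy)phenyl]-4-hydroxypyrrolidine-1-carboxylate F4. 1,1'-Thiocarbonyldiimidazole would convert it into tert-butyl (2R)-2-[2,4-bis(benzyloxy)-3-methoxy-6-(methoxymethoxy)phenyl]-4-[(1H-imidazole-1-carbothioyl)oxy]pyrrolidine-1-carboxylate F5. Bu3SnH with AIBN in hot toluene (Barton–McCombie deoxygenation) returns to the route at 18.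

**Step 15.** Deprotonation at a benzylic OCH2 followed by [1,2]-Wittig rearrangement may compete with ring metalation, and acylation of an aryllithium with two ortho substituents may be sluggish. Conjugate addition of the released hydroxylamine to the ynone would be harmless, since that adduct also closes in step 16. Fallback: setting out from 19, HCl in MeOH would give 3,5-bis(benzyloxy)-4-methoxy-2-[(2R)-1-methylpyrrolidin-2-yl]phenol F6. Acetic anhydride with BF3·OEt2 (Friedel–Crafts/Fries acylation at the only free ring position) would give 1-{2,4-bis(benzyloxy)-6-hydroxy-3-methoxy-5-[(2R)-1-methylpyrrolidin-2-yl]phenyl}ethan-1-one F7. Claisen–Schmidt condensation with 4-(benzyloxy)benzaldehyde (KOH, EtOH) would give (2E)-1-{2,4-bis(benzyloxy)-6-hydroxy-3-methoxy-5-[(2R)-1-methylpyrrolidin-2-yl]phenyl}-3-[4-(benzyloxy)phenyl]prop-2-en-1-one F8. Oxidative cyclisation with catalytic I2 in DMSO comes back to the route at 28. This costs two more steps and exposes the free phenol next to the stereocentre to heat.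

**Step 17.** On warming, the boron phenoxide formed at C5 or C7 may assist cleavage of the neighbouring C6 methyl ether. Complexation of the Lewis acid at nitrogen may also ionise the benzylic C–N bond and erode the configuration. Fallback: setting out from 28, hydrogenolysis (H2, Pd/C, EtOAc/MeOH, rt) gives 29 directly; no new compound arises, and the reaction would be stopped early to spare the benzylic C–N bond.

## Further compounds

F1 | step 9 | N-[(E)-{2,4-bis(benzyloxy)-3-methoxy-6-(methoxymethoxy)phenyl}methylidene]-4-methylbenzenesulfonamide | Cc1ccc(cc1)S(=O)(=O)/N=C/c1c(OCOC)cc(OCc2ccccc2)c(OC)c1OCc1ccccc1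
F2 | step 9 | (2R)-2-[2,4-bis(benzyloxy)-3-methoxy-6-(methoxymethoxy)phenyl]-4-methylidene-1-(4-methylbenzenesulfonyl)pyrrolidine | COCOc1cc(OCc2ccccc2)c(OC)c(OCc2ccccc2)c1[C@H]1CC(=C)CN1S(=O)(=O)c1ccc(C)cc1
F3 | step 9 | (2R)-2-[2,4-bis(benzyloxy)-3-methoxy-6-(methoxymethoxy)phenyl]-4-methylidenepyrrolidine | COCOc1cc(OCc2ccccc2)c(OC)c(OCc2ccccc2)c1[C@H]1CC(=C)CN1
F0 | step 7 | none | none
F4 | step 12 | tert-butyl (2R)-2-[2,4-bis(benzyloxy)-3-methoxy-6-(methoxymethoxy)phenyl]-4-hydroxypyrrolidine-1-carboxylate (both C4 epimers) | COCOc1cc(OCc2ccccc2)c(OC)c(OCc2ccccc2)c1[C@H]1CC(O)CN1C(=O)OC(C)(C)C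
F5 | step 12 | tert-butyl (2R)-2-[2,4-bis(benzyloxy)-3-methoxy-6-(methoxymethoxy)phenyl]-4-[(1H-imidazole-1-carbothioyl)oxy]pyrrolidine-1-carboxylate (both C4 epimers) | COCOc1cc(OCc2ccccc2)c(OC)c(OCc2ccccc2)c1[C@H]1CC(OC(=S)n2ccnc2)CN1C(=O)OC(C)(C)C
F6 | step 15 | 3,5-bis(benzyloxy)-4-methoxy-2-[(2R)-1-methylpyrrolidin-2-yl]phenol | Oc1cc(OCc2ccccc2)c(OC)c(OCc2ccccc2)c1[C@H]1CCCN1C
F7 | step 15 | 1-{2,4-bis(benzyloxy)-6-hydroxy-3-methoxy-5-[(2R)-1-methylpyrrolidin-2-yl]phenyl}ethan-1-one | CC(=O)c1c(O)c([C@H]2CCCN2C)c(OCc2ccccc2)c(OC)c1OCc1ccccc1
F8 | step 15 | (2E)-1-{2,4-bis(benzyloxy)-6-hydroxy-3-methoxy-5-[(2R)-1-methylpyrrolidin-2-yl]phenyl}-3-[4-(benzyloxy)phenyl]prop-2-en-1-one | O=C(/C=C/c1ccc(OCc2ccccc2)cc1)c1c(O)c([C@H]2CCCN2C)c(OCc2ccccc2)c(OC)c1OCc1ccccc1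
F0 | step 17 | none | none
A1 | alternative 1 | tert-butyl (2R)-2-[4-ethoxy-2-hydroxy-5-methoxy-6-(propan-2-yloxy)phenyl]pyrrolidine-1-carboxylate | CCOc1cc(O)c([C@H]2CCCN2C(=O)OC(C)(C)C)c(OC(C)C)c1OC
A2 | alternative 1 | tert-butyl (2R)-2-[3-(1-ethoxyethenyl)-3-methoxy-4-oxo-2-(propan-2-yloxy)cyclobut-1-en-1-yl]pyrrolidine-1-carboxylate (both epimers at the ring sp3 carbon) | CCOC(=C)C1(OC)C(=O)C([C@H]2CCCN2C(=O)OC(C)(C)C)=C1OC(C)C
A3 | alternative 2 | 5,7-bis(benzyloxy)-2-[4-(benzyloxy)phenyl]-6-methoxy-8-[(2R)-1-methylpyrrolidin-2-yl]-4H-chromen-4-one (same structure as 28) | COc1c(OCc2ccccc2)c([C@H]2CCCN2C)c2oc(-c3ccc(OCc4ccccc4)cc3)cc(=O)c2c1OCc1ccccc1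
A4 | alternative 2 | 3,5-bis(benzyloxy)-2-iodo-4-methoxy-6-[(2R)-1-methylpyrrolidin-2-yl]phenol | Oc1c(I)c(OCc2ccccc2)c(OC)c(OCc2ccccc2)c1[C@H]1CCCN1C
A5 | alternative 3 | tert-butyl (2R)-2-{2,4-bis(benzyloxy)-5-{5-[4-(benzyloxy)phenyl]-1,2-oxazol-3-yl}-3-methoxy-6-(methoxymethoxy)phenyl}pyrrolidine-1-carboxylate | COCOc1c(-c2cc(-c3ccc(OCc4ccccc4)cc3)on2)c(OCc2ccccc2)c(OC)c(OCc2ccccc2)c1[C@H]1CCCN1C(=O)OC(C)(C)C
A6 | alternative 3 | 2,4-bis(benzyloxy)-5-[(2R)-1-(tert-butoxycarbonyl)pyrrolidin-2-yl]-3-methoxy-6-(methoxymethoxy)benzonitrile N-oxide | COCOc1c(C#[N+][O-])c(OCc2ccccc2)c(OC)c(OCc2ccccc2)c1[C@H]1CCCN1C(=O)OC(C)(C)C
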